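**Plan**

- Retrosynthesis: the γ-lactam is opened at N–C(OH) and at the amide (ammonia plus a 2-acyl-4-oxo ester). The bond between the ring-A acyl carbon and lactam C-3 is cut next (13-membered ring), then ArCH2–CO, then the two bonds that join rings A and B (intramolecular Diels–Alder), the aryl–O bond and the chains on ring C. Ring A is the cyclohexene, ring B the cyclopentane, ring C the trimethylcyclohexane.
- Enabling feature: the lactam carbon that bears OH, N and the benzylic CH2 is a masked ketone. With the ring-A acyl carbonyl it forms a 1,4-dicarbonyl pair across lactam C-3/C-4, so lactam C-3 is the β-carbon of a 4-oxo-2-enoate and the acyl carbon is an aldehyde used as an acyl anion.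
- Forward order: ring C; triene by three Wittig steps; ketone to nitrile to enone to carbinol; aryl ether; Diels–Alder closes rings A and B together; benzyl alkenyl ketone; Stetter reaction closes the paracyclophane; ammonia closes the lactam last.
- Stereochemistry: one ring-C methyl centre from an organocatalyst; the other ring-C centres by equilibration and axial attack; the carbinol by Felkin–Anh reduction; the four ring-A/B centres by the endo Diels–Alder transition state; the two lactam centres by equilibration in the last step.

Key step: step 18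

Remark on the chemistry: the configurations at the hemiaminal carbon and at lactam C-3 are assumed to be those favoured at equilibrium inside the cyclophane, since both centres are labile (ring-chain tautomerism; β-keto amide enolisation).
Remark on the chemistry: ethyl (E)-3-(tributylstannyl)prop-2-enoate and 2-(triphenylphosphoranylidene)propanal are taken as commercially available.

**Route**

Step 1
Reactants: 1 propanal; 2 pent-1-en-3-one
Product: 3 (S)-2-methyl-5-oxoheptanal
Conditions: (R)-α,α-diphenylprolinol trimethylsilyl ether (10 mol%), ethyl 3,4-dihydroxybenzoate (20 mol%), neat, 4 °C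
Reagents that add atoms: none
Why: Enamine-catalysed asymmetric Michael addition of an aldehyde to a vinyl ketone, in which the diarylmethyl group shields one face of the (E)-enamine and should set the methyl-bearing centre as (S) (the (S)-catalyst gives the (R)-series by the usual face-shielding model, so the (R)-catalyst is used).

Step 2
Reactants: 3 (S)-2-methyl-5-oxoheptanal
Product: 4 (S)-2,4-dimethylcyclohex-2-en-1-one
Conditions: KOH (0.1 M aq), n-Bu4NOH (cat.), Et2O–THF, reflux
Reagents that add atoms: none
Why: Intramolecular aldol condensation of the 1,5-keto aldehyde (the ethyl ketone α-carbon attacks the aldehyde, then dehydration), run under mild biphasic base so that ring closure should outrun enolisation of the aldehyde α-centre.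

Step 3
Reactants: 4 (S)-2,4-dimethylcyclohex-2-en-1-one
Product: 5 (2S,4S)-2,4-dimethylcyclohexan-1-one (cis)
Conditions: H2 (1 atm), Pd/C, EtOAc, rt; then NaOMe (cat.), MeOH, rt
Reagents that add atoms: none
Why: Heterogeneous hydrogenation of the enone followed by base equilibration of the epimerisable C-2 centre should give the cis (diequatorial) ketone under thermodynamic control.

Step 4
Reactants: 5 (2S,4S)-2,4-dimethylcyclohexan-1-one
Product: 6 (4R,6S)-2-(hydroxymethylidene)-4,6-dimethylcyclohexan-1-one
Conditions: NaH, HCO2Et, THF, 0 °C → rt; aq HCl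
Reagents that add atoms: ethyl formate, O=COCC
Why: Claisen formylation under equilibrating conditions should occur at the methylene α-carbon, because only that adduct is held as a stabilised enolate, while the methyl-bearing α-centre stays equatorial.

Step 5
Reactants: 6 (4R,6S)-2-(hydroxymethylidene)-4,6-dimethylcyclohexan-1-one
Product: 7 (1S,3S,5R)-1,3,5-trimethyl-2-oxocyclohexane-1-carbaldehyde
Conditions: MeI, K2CO3, acetone, reflux
Reagents that add atoms: iodomethane, CI
Why: C-Methylation of the hydroxymethylene ketone (stabilised β-dicarbonyl enolate alkylation) in which the electrophile should enter axially on the chair that keeps both ring methyls equatorial, so the new quaternary methyl is trans to them and the formyl group equatorial.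

Step 6
Reactants: 7 (1S,3S,5R)-1,3,5-trimethyl-2-oxocyclohexane-1-carbaldehyde
Product: 8 (E)-2-methyl-3-[(1S,3S,5R)-1,3,5-trimethyl-2-oxocyclohexyl]prop-2-enal
Conditions: Ph3P=C(Me)CHO (1.3 equiv), toluene, 110 °C
Reagents that add atoms: 2-(triphenylphosphoranylidene)propanal, CC(C=O)=P(c1ccccc1)(c1ccccc1)c1ccccc1
Why: Wittig olefination with a stabilised formyl ylide should react only at the aldehyde (the flanked ring ketone is inert) and give the (E)-2-methyl enal, as is usual for stabilised ylides.

Step 7
Reactants: 8 (E)-2-methyl-3-[(1S,3S,5R)-1,3,5-trimethyl-2-oxocyclohexyl]prop-2-enal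
Product: 9 (2E,4E)-2,4-dimethyl-5-[(1S,3S,5R)-1,3,5-trimethyl-2-oxocyclohexyl]penta-2,4-dienal
Conditions: Ph3P=C(Me)CHO (1.5 equiv), toluene, 110 °C
Reagents that add atoms: 2-(triphenylphosphoranylidene)propanal, CC(C=O)=P(c1ccccc1)(c1ccccc1)c1ccccc1
Why: A second Wittig reaction with the same stabilised ylide extends the enal by one (E)-trisubstituted alkene, and this geometry later decides the configuration of the ring-A quaternary carbon.

Step 8
Reactants: 9 (2E,4E)-2,4-dimethyl-5-[(1S,3S,5R)-1,3,5-trimethyl-2-oxocyclohexyl]penta-2,4-dienal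
Product: 10 (2S,4R,6S)-2-[(1E,3E)-2,4-dimethylhexa-1,3,5-trien-1-yl]-2,4,6-trimethylcyclohexan-1-one
Conditions: Ph3PCH3Br, KN(SiMe3)2, THF, 0 °C; then 9, −78 → 0 °C
Reagents that add atoms: methyltriphenylphosphonium bromide, C[P+](c1ccccc1)(c1ccccc1)c1ccccc1.[Br-]
Why: Wittig methylenation should take place at the unhindered dienal carbonyl only, since the ring ketone lies between a quaternary and a tertiary carbon.

Step 9
Reactants: 10 (2S,4R,6S)-2-[(1E,3E)-2,4-dimethylhexa-1,3,5-trien-1-yl]-2,4,6-trimethylcyclohexan-1-one
Product: 11 (1R,2S,4R,6S)-2-[(1E,3E)-2,4-dimethylhexa-1,3,5-trien-1-yl]-2,4,6-trimethylcyclohexane-1-carbonitrile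
Conditions: TosMIC, KOt-Bu, DME, EtOH (2 equiv), 0 → 40 °C
Reagents that add atoms: p-toluenesulfonylmethyl isocyanide, Cc1ccc(cc1)S(=O)(=O)C[N+]#[C-]
Why: van Leusen reductive cyanation homologates the ketone with base-only reagents that the triene tolerates, and final protonation of the nitrile-stabilised carbanion should occur axially, anti to the adjacent axial methyl, placing the cyano group equatorial (this centre is again epimerisable and thermodynamically equatorial in enone 16).

Step 10
Reactants: 12 3,3-diethoxyprop-1-yne
Product: 13 (E)-tributyl(3,3-diethoxyprop-1-en-1-yl)stannane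
Conditions: Bu3SnH, PdCl2(PPh3)2 (2 mol%), THF, 0 °C → rt
Reagents that add atoms: tributyltin hydride, CCCC[SnH](CCCC)CCCC
Why: Palladium-catalysed syn-hydrostannation of the terminal alkyne should place tin at the unhindered terminus and give the (E)-alkenylstannane, any internal isomer being removed by chromatography.

Step 11
Reactants: 11 (1R,2S,4R,6S)-2-[(1E,3E)-2,4-dimethylhexa-1,3,5-trien-1-yl]-2,4,6-trimethylcyclohexane-1-carbonitrile; 13 (E)-tributyl(3,3-diethoxyprop-1-en-1-yl)stannane
Product: 16 (E)-1-[(1R,2S,4R,6S)-2-((1E,3E)-2,4-dimethylhexa-1,3,5-trien-1-yl)-2,4,6-trimethylcyclohexyl]-4,4-diethoxybut-2-en-1-one, via vinyllithium 14 (not isolated), via N-lithio ketimine 15 (not isolated)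
Conditions: 13, n-BuLi, THF, −78 °C; then 11, −78 → 0 °C; then AcOH/NaOAc buffer (pH 5), THF–H2O, 0 °C
Reagents that add atoms: water, O
Why: Tin–lithium exchange gives the (E)-alkenyllithium with retention, which should add once to the nitrile because the N-lithio ketimine resists further addition, and buffered hydrolysis releases the enone while the acetal survives.

Step 12
Reactants: 16 (E)-1-[(1R,2S,4R,6S)-2-((1E,3E)-2,4-dimethylhexa-1,3,5-trien-1-yl)-2,4,6-trimethylcyclohexyl]-4,4-diethoxybut-2-en-1-one
Product: 17 (1S,2E)-1-[(1R,2S,4R,6S)-2-((1E,3E)-2,4-dimethylhexa-1,3,5-trien-1-yl)-2,4,6-trimethylcyclohexyl]-4,4-diethoxybut-2-en-1-ol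
Conditions: NaBH4, CeCl3·7H2O, MeOH, −78 °C
Reagents that add atoms: none
Why: Luche 1,2-reduction of the enone under Felkin–Anh control, in which hydride should attack anti to the quaternary ring carbon (the large α-substituent) and past the α-hydrogen, setting the carbinol centre as (S) as the target requires.

Step 13
Reactants: 17 (1S,2E)-1-[(1R,2S,4R,6S)-2-((1E,3E)-2,4-dimethylhexa-1,3,5-trien-1-yl)-2,4,6-trimethylcyclohexyl]-4,4-diethoxybut-2-en-1-ol; 18 4-fluorobenzaldehyde
Product: 19 4-{[(1S,2E)-1-((1R,2S,4R,6S)-2-((1E,3E)-2,4-dimethylhexa-1,3,5-trien-1-yl)-2,4,6-trimethylcyclohexyl)-4,4-diethoxybut-2-en-1-yl]oxy}benzaldehyde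
Conditions: KN(SiMe3)2, THF–DMF, 0 °C; then 18, 0 °C → rt
Reagents that add atoms: none
Why: Nucleophilic aromatic substitution (addition–elimination) of the potassium alkoxide on the para-formyl-activated aryl fluoride forms the aryl ether at oxygen, so the hindered carbinol carbon is never attacked and its configuration is retained.

Step 14
Reactants: 19 4-{[(1S,2E)-1-((1R,2S,4R,6S)-2-((1E,3E)-2,4-dimethylhexa-1,3,5-trien-1-yl)-2,4,6-trimethylcyclohexyl)-4,4-diethoxybut-2-en-1-yl]oxy}benzaldehyde
Product: 20 benzylic alcohol of 19 (CH2OH in place of the aryl CHO)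
Conditions: NaBH4, MeOH–THF, 0 °C
Reagents that add atoms: none
Why: Borohydride reduction of the aryl aldehyde is done here, while the enal is still masked as its acetal, so that only one aldehyde is present.

Step 15
Reactants: 20 benzylic alcohol of 19
Product: 22 tricyclic aldehyde (decahydrofluorene core of the target with CHO on the ring-A carbon between the quaternary carbon and the A/B fusion carbon and a 4-(hydroxymethyl)phenoxy group on ring B; all nine core stereocentres as in the target), via enal 21 (not isolated)
Conditions: PPTS (cat.), acetone–H2O, rt; then toluene, BHT (cat.), 110 °C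
Reagents that add atoms: water, O
Why: Acetal hydrolysis unmasks the (E)-enal, which should undergo an intramolecular Diels–Alder reaction through the formyl-endo transition state with the three-atom tether to give trans-fused rings A and B; the (E,E)-diene geometry puts the vinyl group cis and the methyl trans to the formyl group at the new quaternary carbon, and the diene carbon takes the pseudo-equatorial position cis to the angular methyl on the forming trans-hydrindane.

Step 16
Reactants: 22 tricyclic aldehyde
Product: 23 benzylic chloride of 22 (CH2Cl in place of CH2OH)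
Conditions: PPh3, N-chlorosuccinimide, CH2Cl2, −20 → 0 °C
Reagents that add atoms: N-chlorosuccinimide, ClN1C(=O)CCC1=O
Why: Appel-type chlorination of the electron-rich benzylic alcohol under neutral conditions should leave the hindered aldehyde and the alkenes untouched.

Step 17
Reactants: 23 benzylic chloride of 22; 24 ethyl (E)-3-(tributylstannyl)prop-2-enoate
Product: 25 ethyl (E)-4-oxo-5-aryl-pent-2-enoate in which the aryl group is the 4-oxyphenyl unit of tricyclic aldehyde 22
Conditions: 24, CO (3 atm), PdCl2(PPh3)2 (5 mol%), THF, 55 °C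
Reagents that add atoms: carbon monoxide, [C-]#[O+]
Why: Carbonylative Stille coupling (oxidative addition of the benzylic chloride, CO insertion, transfer of the (E)-alkenyl group from tin with retention) should give the benzyl alkenyl ketone without a nucleophilic organometallic that could attack the aldehyde.

Step 18
Reactants: 25 ethyl (E)-4-oxo-5-aryl-pent-2-enoate of the tricyclic aldehyde
Product: 26 13-membered paracyclophane 2-acyl-4-oxo ester (ethyl ester on the carbon between the ring-A ketone and the CH2 of the benzylic ketone; this carbon as a mixture of epimers)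
Conditions: 3-benzyl-5-(2-hydroxyethyl)-4-methylthiazolium chloride (30 mol%), Et3N (60 mol%), 1,4-dioxane, 80 °C, slow addition of 25 (final 2 mM)
Reagents that add atoms: none
Why: Proposed new method: the thiazol-2-ylidene adds to the ring-A aldehyde and proton transfer gives the Breslow enaminol, an acyl anion equivalent, which adds to the alkene carbon β to the benzylic ketone (α to the ester) of the tethered 4-oxo-2-enoate, after which protonation and loss of the carbene give the 2-acyl-4-oxo ester. The closest known reaction types are intramolecular Stetter reactions that close five- and six-membered rings and intermolecular Stetter additions of aliphatic aldehydes to 4-oxo-2-enoates, whereas a 13-membered version is not established. The macrocycle closes in the 13-endo-trig mode, both alkene carbons ending inside the ring. The only new stereocentre (the carbon between the two carbonyls) is a labile β-keto ester centre that needs no control here and is set by equilibration in step 19, and the α-centre of the aldehyde should be retained because the carbene reacts at the carbonyl carbon. The step needs regioselectivity for the ketone-β carbon (secured by the stronger acceptor character of the ketone, which also gives the smaller ring), chemoselectivity over benzoin dimerisation and oligomerisation (secured by the neopentyl-like hindrance of the aldehyde and high dilution) and proximity of the two ends (secured by the rigid cis arrangement of the aryloxy and formyl groups on the two carbons that flank the A/B fusion carbon).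

Step 19
Reactants: 26 13-membered paracyclophane 2-acyl-4-oxo ester
Product: 27 target CNP0450261.1
Conditions: NH3 (7 M in MeOH), rt → 40 °C
Reagents that add atoms: ammonia, N
Why: Ammonia condenses with the unhindered benzylic ketone and the hemiaminal nitrogen acylates on the ester (5-exo-trig lactamisation of a γ-keto ester) to give the 5-hydroxy γ-lactam, while the hemiaminal carbon and lactam C-3 should equilibrate under the basic conditions to the configurations favoured inside the cyclophane.

**Compound list**

1 | propanal | CCC=O | starting material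
2 | pent-1-en-3-one | CCC(=O)C=C | starting material
3 | (S)-2-methyl-5-oxoheptanal | O=C[C@@H](C)CCC(=O)CC | intermediate
4 | (S)-2,4-dimethylcyclohex-2-en-1-one | O=C1C(C)=C[C@@H](C)CC1 | intermediate
5 | (2S,4S)-2,4-dimethylcyclohexan-1-one | O=C1[C@@H](C)C[C@@H](C)CC1 | intermediate
6 | (4R,6S)-2-(hydroxymethylidene)-4,6-dimethylcyclohexan-1-one | O=C1[C@@H](C)C[C@@H](C)CC1=CO | intermediate
7 | (1S,3S,5R)-1,3,5-trimethyl-2-oxocyclohexane-1-carbaldehyde | O=C1[C@@H](C)C[C@@H](C)C[C@]1(C=O)C | intermediate
8 | (E)-2-methyl-3-[(1S,3S,5R)-1,3,5-trimethyl-2-oxocyclohexyl]prop-2-enal | O=C1[C@@H](C)C[C@@H](C)C[C@]1(/C=C(C)/C=O)C | intermediate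
9 | (2E,4E)-2,4-dimethyl-5-[(1S,3S,5R)-1,3,5-trimethyl-2-oxocyclohexyl]penta-2,4-dienal | O=C1[C@@H](C)C[C@@H](C)C[C@]1(/C=C(C)/C=C(C)/C=O)C | intermediate
10 | (2S,4R,6S)-2-[(1E,3E)-2,4-dimethylhexa-1,3,5-trien-1-yl]-2,4,6-trimethylcyclohexan-1-one | O=C1[C@@H](C)C[C@@H](C)C[C@]1(/C=C(C)/C=C(C)/C=C)C | intermediate
11 | (1R,2S,4R,6S)-2-[(1E,3E)-2,4-dimethylhexa-1,3,5-trien-1-yl]-2,4,6-trimethylcyclohexane-1-carbonitrile | N#C[C@@H]1[C@@H](C)C[C@@H](C)C[C@]1(/C=C(C)/C=C(C)/C=C)C | intermediate
12 | 3,3-diethoxyprop-1-yne | C#CC(OCC)OCC | starting material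
13 | (E)-tributyl(3,3-diethoxyprop-1-en-1-yl)stannane | CCCC[Sn](CCCC)(CCCC)/C=C/C(OCC)OCC | intermediate
14 | (E)-(3,3-diethoxyprop-1-en-1-yl)lithium (not isolated) | [Li]/C=C/C(OCC)OCC | intermediate
15 | N-lithio ketimine of enone 16 (not isolated) | CCOC(OCC)/C=C/C(=N[Li])[C@@H]1[C@@H](C)C[C@@H](C)C[C@]1(/C=C(C)/C=C(C)/C=C)C | intermediate
16 | (E)-1-[(1R,2S,4R,6S)-2-((1E,3E)-2,4-dimethylhexa-1,3,5-trien-1-yl)-2,4,6-trimethylcyclohexyl]-4,4-diethoxybut-2-en-1-one | CCOC(OCC)/C=C/C(=O)[C@@H]1[C@@H](C)C[C@@H](C)C[C@]1(/C=C(C)/C=C(C)/C=C)C | intermediate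
17 | (1S,2E)-allylic alcohol from 16 | CCOC(OCC)/C=C/[C@H](O)[C@@H]1[C@@H](C)C[C@@H](C)C[C@]1(/C=C(C)/C=C(C)/C=C)C | intermediate
18 | 4-fluorobenzaldehyde | O=Cc1ccc(F)cc1 | starting material
19 | 4-formylphenyl ether of 17 | CCOC(OCC)/C=C/[C@H](Oc1ccc(C=O)cc1)[C@@H]1[C@@H](C)C[C@@H](C)C[C@]1(/C=C(C)/C=C(C)/C=C)C | intermediate
20 | 4-(hydroxymethyl)phenyl ether of 17 | CCOC(OCC)/C=C/[C@H](Oc1ccc(CO)cc1)[C@@H]1[C@@H](C)C[C@@H](C)C[C@]1(/C=C(C)/C=C(C)/C=C)C | intermediate
21 | (2E,4S)-4-aryloxy enal from 20 (not isolated) | O=C/C=C/[C@H](Oc1ccc(CO)cc1)[C@@H]1[C@@H](C)C[C@@H](C)C[C@]1(/C=C(C)/C=C(C)/C=C)C | intermediate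
22 | tricyclic aldehyde with 4-(hydroxymethyl)phenoxy group | C=C[C@@]1(C)C=C(C)[C@@H]2[C@@H]([C@H]1C=O)[C@H](Oc4ccc(CO)cc4)[C@@H]3[C@@H](C)C[C@@H](C)C[C@]32C | intermediate
23 | tricyclic aldehyde with 4-(chloromethyl)phenoxy group | C=C[C@@]1(C)C=C(C)[C@@H]2[C@@H]([C@H]1C=O)[C@H](Oc4ccc(CCl)cc4)[C@@H]3[C@@H](C)C[C@@H](C)C[C@]32C | intermediate
24 | ethyl (E)-3-(tributylstannyl)prop-2-enoate | CCCC[Sn](CCCC)(CCCC)/C=C/C(=O)OCC | starting material
25 | tricyclic aldehyde carrying the ethyl (E)-4-oxo-5-arylpent-2-enoate chain | C=C[C@@]1(C)C=C(C)[C@@H]2[C@@H]([C@H]1C=O)[C@H](Oc4ccc(CC(=O)/C=C/C(=O)OCC)cc4)[C@@H]3[C@@H](C)C[C@@H](C)C[C@]32C | intermediate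
26 | 13-membered paracyclophane 2-acyl-4-oxo ester | C=C[C@@]1(C)C=C(C)[C@@H]2[C@@H]3[C@H](Oc4ccc(cc4)CC(=O)CC(C(=O)OCC)C(=O)[C@H]31)[C@@H]1[C@@H](C)C[C@@H](C)C[C@]12C | intermediate
27 | CNP0450261.1 | C=C[C@@]1(C)C=C(C)[C@@H]2[C@@H]3[C@H](Oc4ccc(cc4)C[C@@]4(O)C[C@H](C(=O)N4)C(=O)[C@H]31)[C@@H]1[C@@H](C)C[C@@H](C)C[C@]12C | target

**Step count and risks**

Total step count: 19. Longest linear sequence: 18 steps (steps 1–9 and 11–19); step 10 prepares the side-chain stannane.

Steps most likely to fail:

1. Step 18 (Proposed new method). The carbene may not engage the hindered aldehyde, or intermolecular conjugate addition and base-induced oligomerisation through the benzylic ketone enolate may outrun closure of the strained ring. The fallback is an acyl radical macrocyclisation from a selenoester, a known reaction type. It sets out from 25, which is oxidised (NaClO2, NaH2PO4, 2-methylbut-2-ene, t-BuOH–H2O) to the carboxylic acid F1. The acid is converted with (PhSe)2 and PBu3 into the Se-phenyl selenoester F2. Slow addition of Bu3SnH and AIBN to F2 in benzene at 80 °C at high dilution (under CO if decarbonylation shows) generates the acyl radical, which should add to the same alkene carbon and, after hydrogen transfer, give 26, where the route is rejoined.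

2. Step 15. Endo or facial selectivity may be poor at 110 °C, or cycloaddition at the fully substituted diene terminus may be so slow that loss of the aryloxide from the γ-aryloxy enal competes. The fallback is a Lewis-acid-promoted cycloaddition one stage earlier, where no acid-labile benzylic alcohol is present. It sets out from 19, whose acetal is hydrolysed (PPTS, acetone–H2O) to the enal dialdehyde F3. Me2AlCl in CH2Cl2 at −78 to −20 °C should promote the intramolecular Diels–Alder reaction of the complexed enal to the tricyclic dialdehyde F4. Luche-type reduction (NaBH4, CeCl3·7H2O, EtOH–H2O, −15 °C) of the unhindered aromatic aldehyde in the presence of the flanked aliphatic one then returns to 22.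

3. Step 11. Deprotonation α to the hindered nitrile may replace addition, or the hindered ketimine may hydrolyse only under conditions that also cleave the acetal. The fallback goes through the aldehyde. It sets out from 11, which is reduced with i-Bu2AlH (toluene, −78 °C; aqueous tartrate work-up) to the aldehyde F5. Addition of vinyllithium 14 gives the allylic alcohol F6 as a mixture of carbinol epimers. Oxidation with MnO2 (CH2Cl2) converges both epimers on enone 16.

Further compounds
F1 | step 18 | carboxylic acid from 25 (CO2H in place of CHO) | C=C[C@@]1(C)C=C(C)[C@@H]2[C@@H]([C@H]1C(=O)O)[C@H](Oc4ccc(CC(=O)/C=C/C(=O)OCC)cc4)[C@@H]3[C@@H](C)C[C@@H](C)C[C@]32C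
F2 | step 18 | Se-phenyl selenoester of F1 | C=C[C@@]1(C)C=C(C)[C@@H]2[C@@H]([C@H]1C(=O)[Se]c5ccccc5)[C@H](Oc4ccc(CC(=O)/C=C/C(=O)OCC)cc4)[C@@H]3[C@@H](C)C[C@@H](C)C[C@]32C
F3 | step 15 | enal dialdehyde from 19 | O=C/C=C/[C@H](Oc1ccc(C=O)cc1)[C@@H]1[C@@H](C)C[C@@H](C)C[C@]1(/C=C(C)/C=C(C)/C=C)C
F4 | step 15 | tricyclic dialdehyde (4-formylphenoxy analogue of 22) | C=C[C@@]1(C)C=C(C)[C@@H]2[C@@H]([C@H]1C=O)[C@H](Oc4ccc(C=O)cc4)[C@@H]3[C@@H](C)C[C@@H](C)C[C@]32C
F5 | step 11 | (1R,2S,4R,6S)-2-[(1E,3E)-2,4-dimethylhexa-1,3,5-trien-1-yl]-2,4,6-trimethylcyclohexane-1-carbaldehyde | O=C[C@@H]1[C@@H](C)C[C@@H](C)C[C@]1(/C=C(C)/C=C(C)/C=C)C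
F6 | step 11 | allylic alcohol from F5 (both carbinol epimers) | CCOC(OCC)/C=C/C(O)[C@@H]1[C@@H](C)C[C@@H](C)C[C@]1(/C=C(C)/C=C(C)/C=C)C
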